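Making target cannot have emptied the delta flask of partner: 0.00615 M of target at 3.00 h stands against 0.055 M of partner charged, yet the target reading goes from 12.3% to 11.5% by 5.00 h. So I take it that partner fades by itself, and I read its clock from the target.

| flask | substrate | partner | precatalyst | remark | time |
|---|---|---|---|---|---|
| delta | 0.050 M | 0.055 M | 75 µM | run made earlier |  |
| eta | 0.050 M | 0.055 M | 110 µM | run made earlier |  |
| midnight | 0.050 M | 0.0550 M | 75 µM | a closed flask charged with all of it at once and left for 5.0 h | 5.0 h |
| summer | 0.050 M (fed, over 4.00 h) | 0.0550 M | 75 µM | a stirred flask in which substrate is dosed at a steady rate over 4.00 h without added volume, worked up at 5.0 h | 5.0 h |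
| spring | 0.050 M | 0.0550 M (fed, over 4.00 h) | 75 µM | all but partner at the start; partner goes in evenly over 4.00 h, the run ends at 5.0 h | 5.0 h |
| dawn | 0.050 M | 0.0550 M | 75 µM | one stirred flow tank at steady state, fed with the mixture as stated, mean residence time 5.0 h |  |

delta run (percent of the substrate charged)

| time / h | open intermediate / % | target / % | substrate / % |
|---|---|---|---|
| 0.417 | 7.6 | 0.3 | 91.0 |
| 0.667 | 17.5 | 2.1 | 82.5 |
| 1.00 | 29.0 | 3.1 | 67.1 |
| 2.00 | 56.8 | 9.6 | 34.2 |
| 3.00 | 73.3 | 12.3 | 16.3 |
| 5.00 | 84.0 | 11.5 | 2.6 |

eta run (percent of the substrate charged)

| time / min | open intermediate / % | target / % | substrate / % |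
|---|---|---|---|
| 2.50 | 1.0 | 0.5 | 99.8 |
| 4.00 | 0.4 | 0.3 | 99.1 |
| 6.00 | 0.4 | 0 | 98.3 |
| 10.0 | 2.9 | 0.6 | 98.7 |
| 20.0 | 8.1 | 0.8 | 91.6 |
| 30.0 | 15.1 | 0.6 | 84.6 |

(scatter of a reading: 0.5 percentage points)

- the stated concentrations are those of everything mixed, before any reaction; amounts are the same in each set-up
- the numbers in the tables scatter by 0.5 percentage points (one standard deviation)
- the feed brings no volume worth counting
- the earlier runs were made in a closed, stirred flask

* the set-up with the highest amount of open intermediate at the outlet or at the end, in percent of the substrate put in ("none" if the first two lie within 2 percentage points) (midnight / summer / spring / dawn / none)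
* amount of open intermediate at the outlet or at the end, in percent of the substrate put in, midnight
* amount of open intermediate at the outlet or at the end, in percent of the substrate put in, summer
* amount of open intermediate at the outlet or at the end, in percent of the substrate put in, spring
* amount of open intermediate at the outlet or at the end, in percent of the substrate put in, dawn

Let s be the target gained per hour per open intermediate present, a pseudo-first-order constant that I expect to follow partner. In delta, s is 0.152 h⁻¹ over the hour ending at 2.00 h and 0.0415 h⁻¹ over the next. This gives a fading constant k of 1.29 h⁻¹ and a partner half-life tB, the time in which s halves, of 0.535 h. Carried back to fresh partner, s is 1.06 h⁻¹.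

In dawn, fresh feed keeps partner at 13.4% of its charge, so target over open intermediate is 0.707. Delta's substrate constant 0.708 h⁻¹ leaves 22.0% unconverted, so I reckon dawn at 45.7%. In spring, the feed holds a partner plateau of 0.0106 M, so s stays near 0.204 h⁻¹, higher than delta's late value, and I put spring well under midnight, which repeats delta's 84.0%. Summer keeps about 17.4% of substrate unconverted by my reckoning, more than delta's 2.6%. That leaves summer about 82.6% for open intermediate and target together, less than delta's reading of 84.0% for open intermediate by itself, so I put midnight first, though I have not reckoned summer's target.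

The forecast says none, with 84.5%, 79%, 85% and 67% for midnight, summer, spring and dawn, holding that “partner feed roughly matches the delta consumption rate”.

The flask gives midnight as best, with 84.5%, 81.6%, 63.5% and 49.8% in that order.

    partner + catalyst intermediate → free catalyst + target (k = 435 L mol⁻¹ min⁻¹)
    substrate + free catalyst → free catalyst + open intermediate (k = 307 L mol⁻¹ min⁻¹)
    partner → decomposed reagent (k = 0.0190 min⁻¹)
    precatalyst → free catalyst (k = 0.0139 min⁻¹)
    free catalyst + open intermediate ⇌ catalyst intermediate (K = 19.0 L mol⁻¹, k = 1100 L mol⁻¹ min⁻¹)

Dawn ends with 29.5% of target beside 49.8% of open intermediate, a ratio of 0.592 against my 0.707. Open intermediate survives in dawn through partner turning into decomposed reagent, together with catalyst intermediate returning to free catalyst and open intermediate: without the first, dawn gives 22.5%, and without the second, 9.37%. Taken to spring, tB turns the feed rate into a plateau of 0.0106 M, and the highest partner concentration in spring is 0.00859 M.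

All runs come from a simulation with constants of no real substance; noise was put on by code.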